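## Retrosynthetic overview

- The strategy rests on the spiro carbon C15′ of the benzofuranone: it carries the aryl carbon C14′, the single carbonyl carbon C16′ and two carbons (C12, Cb) of the cyclohexane ring C12–C13–C14–Ca–Cb–C15′. This 1-aryl-cyclohexane-1-carbonyl unit is what a 1-aryl-cycloheptene oxide delivers when a ring carbon shifts to the benzylic carbon and the carbon it leaves becomes a formyl group.
- Key disconnection C12–C15′: lactone 49 ⇐ lactol 48 ⇐ aldehyde 46 ⇐ epoxide 45 (Meinwald ring contraction) ⇐ aryl cycloheptene 44 ⇐ diene 42 (ring-closing metathesis forms C15′=C16′).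
- Diene 42 ⇐ allylic alcohol 33 (decalin, from carnosic acid by cleavage of its catechol ring) + aryl dioxinone 19 (tricycle from sclareol, aryl–C15′ bond by Negishi coupling). The union is an acylketene esterification, then a dianionic Carroll rearrangement (sets C12) with decarboxylative methylenation (C13=CH2), then CBS reduction (sets C14).
- The C8 methylene of the decalin is kept latent as the Δ8 alkene with a C17 pivalate until the cycloheptene is closed, because a C12 alkenyl group and a C8 methylene would otherwise close a cyclopentene. Palladium/formate transposition then releases it and sets C9–H.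
- Ring order: aromatic ring of the tricycle (aldol closure, aromatisation) → cycloheptene (metathesis) → cyclohexane (ring contraction) → lactone ring (lactol oxidation).

Key step: step 31

Remark on labels (no change of structure): decalin unit C1–C10, C17 = carbon on C8 (the former arene CH of carnosic acid), C20 = carboxyl carbon on C10; linker C11–C14 (C13 carries the methylene), Ca and Cb = the two ring CH2 groups between C14 and C15′; aryl tricycle C1′–C14′ (podocarpane numbering); C15′ = spiro carbon, C16′ = lactone carbonyl carbon. The "α face" of the linker ring is the face that carries C11. TBS = tert-butyldimethylsilyl, TES = triethylsilyl, TMSE = 2-(trimethylsilyl)ethyl, Piv = pivaloyl.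

Assumption: (−)-sclareol, carnosic acid, 2,2,6-trimethyl-4H-1,3-dioxin-4-one and (S)-but-3-yn-2-ol are bought; all reagents named under the steps are standard commercial chemicals.

## Route

### Aryl fragment (from sclareol)

Step 1
Reactants: 1 (−)-sclareol
Product: 4 8α-hydroxy-14,15-dinorlabdan-13-one, via tetraol 2 (not isolated), via hydroxy aldehyde 3 (not isolated)
Conditions: OsO4 (cat.), NaIO4 (3.5 equiv), THF/H2O, rt
Reagents that add atoms: none
Why: Lemieux–Johnson dihydroxylation and periodate cleavage of the vinyl group, followed by periodate cleavage of the tertiary α-hydroxy aldehyde so formed, should leave the methyl ketone without touching any stereocentre.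

Step 2
Reactants: 4 8α-hydroxy-14,15-dinorlabdan-13-one
Product: 5 14,15-dinorlabd-8(17)-en-13-one
Conditions: SOCl2, pyridine, CH2Cl2, −78 °C
Reagents that add atoms: none
Why: E2 dehydration of the chlorosulfite should favour the exocyclic alkene, because the equatorial C8 leaving group has antiperiplanar hydrogen only on the C17 methyl group.

Step 3
Reactants: 5 14,15-dinorlabd-8(17)-en-13-one
Product: 7 14,15,17-trinorlabdane-8,13-dione, via ozonide 6 (not isolated)
Conditions: O3, CH2Cl2, −78 °C; then Me2S, −78 °C → rt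
Reagents that add atoms: ozone, [O-][O+]=O
Why: Ozonolysis of the only alkene with reductive work-up should give the C8 ketone with loss of C17.

Step 4
Reactants: 7 14,15,17-trinorlabdane-8,13-dione
Product: 8 (+)-podocarp-8(14)-en-13-one
Conditions: NaOMe, MeOH, reflux
Reagents that add atoms: none
Why: Intramolecular aldol condensation of the 1,5-diketone (the ring-closing half of a Robinson annulation) should join C14 to C8 and dehydrate to the conjugated enone, C9 keeping its stable equatorial side chain (9α-H).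

Step 5
Reactants: 8 (+)-podocarp-8(14)-en-13-one
Product: 9 podocarpa-8,11,13-trien-13-ol
Conditions: CuBr2 (2.2 equiv), LiBr, MeCN, reflux
Reagents that add atoms: none
Why: α′-Bromination by CuBr2 and loss of HBr give a cross-conjugated dienone that tautomerises to the phenol (oxidative aromatisation), C9 becoming sp2.

Step 6
Reactants: 9 podocarpa-8,11,13-trien-13-ol
Product: 10 14-bromopodocarpa-8,11,13-trien-13-ol
Conditions: NBS (1.0 equiv), i-Pr2NH (10 mol%), CH2Cl2, 0 °C
Reagents that add atoms: N-bromosuccinimide, O=C1CCC(=O)N1Br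
Why: Amine-mediated ortho-selective electrophilic bromination should take the ortho position next to the alicyclic ring (C14), the site favoured in phenols of the 5,6,7,8-tetrahydro-2-naphthol type, the para position C9 being blocked.

Step 7
Reactants: 10 14-bromopodocarpa-8,11,13-trien-13-ol
Product: 11 14-bromo-13-(TBS-oxy)podocarpa-8,11,13-triene
Conditions: TBSCl, imidazole, DMF, rt
Reagents that add atoms: tert-butyldimethylsilyl chloride, CC(C)(C)[Si](C)(C)Cl
Why: Imidazole-promoted silylation protects the phenol for the oxidation and organometallic steps that follow.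

Step 8
Reactants: 11 14-bromo-13-(TBS-oxy)podocarpa-8,11,13-triene
Product: 12 14-bromo-13-(TBS-oxy)podocarpa-8,11,13-trien-7-one
Conditions: Rh2(cap)4 (1 mol%, cap = caprolactamate), t-BuOOH, NaHCO3, ClCH2CH2Cl, 40 °C
Reagents that add atoms: tert-butyl hydroperoxide, CC(C)(C)OO
Why: Dirhodium-catalysed benzylic C–H oxidation should convert the only benzylic methylene (C7) into the aryl ketone while the silyl ether and the bromide are inert.

Step 9
Reactants: 12 14-bromo-13-(TBS-oxy)podocarpa-8,11,13-trien-7-one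
Product: 13 (7S)-14-bromo-13-(TBS-oxy)podocarpa-8,11,13-trien-7β-ol
Conditions: (R)-2-methyl-CBS-oxazaborolidine (20 mol%), BH3·SMe2, THF, −20 °C
Reagents that add atoms: none
Why: Corey–Bakshi–Shibata reduction with the (R)-catalyst, the aryl group acting as the large substituent, should deliver hydride to the α face and give the (7S)-7β-alcohol, which is also the product of axial attack.

Step 10
Reactants: 13 (7S)-14-bromo-13-(TBS-oxy)podocarpa-8,11,13-trien-7β-ol
Product: 14 7β-triethylsilyl ether of 13
Conditions: TESOTf, 2,6-lutidine, CH2Cl2, −78 → 0 °C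
Reagents that add atoms: triethylsilyl trifluoromethanesulfonate, CC[Si](CC)(CC)OS(=O)(=O)C(F)(F)F
Why: Silylation with the reactive triflate protects the hindered benzylic alcohol as a base-stable ether that can later be removed beside tert-butyldimethylsilyl ethers.

Step 11
Reactants: 15 2,2,6-trimethyl-4H-1,3-dioxin-4-one
Product: 17 6-(3-bromobut-3-en-1-yl)-2,2-dimethyl-4H-1,3-dioxin-4-one, via lithium dienolate 16 (not isolated)
Conditions: LDA, THF, −78 °C; then 2,3-dibromopropene, DMPU, −78 → −20 °C
Reagents that add atoms: 2,3-dibromopropene, C=C(Br)CBr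
Why: γ-Alkylation (SN2) of the dioxinone dienolate at the allylic bromide end of the dihalide should give the 2-bromoalkene, the vinylic bromide being untouched at low temperature.

Step 12
Reactants: 14 7β-triethylsilyl ether of 13; 17 6-(3-bromobut-3-en-1-yl)-2,2-dimethyl-4H-1,3-dioxin-4-one
Product: 19 aryl dioxinone, via arylzinc chloride 18 (not isolated)
Conditions: Mg, LiCl, ZnCl2, THF, 25 °C; then 17, Pd(OAc)2 (5 mol%), SPhos, THF, 50 °C
Reagents that add atoms: none
Why: Magnesium insertion in the presence of ZnCl2 gives the arylzinc chloride without a free aryllithium (no retro-Brook silyl shift), and Negishi coupling with the 2-bromoalkene under a bulky biarylphosphine–palladium catalyst should form the hindered aryl–C15′ bond.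

### Decalin fragment (from carnosic acid)

Step 13
Reactants: 20 carnosic acid
Product: 21 2-(trimethylsilyl)ethyl carnosate
Conditions: 2-(trimethylsilyl)ethyl 2,2,2-trichloroacetimidate, toluene, 100 °C, Ar
Reagents that add atoms: 2-(trimethylsilyl)ethyl 2,2,2-trichloroacetimidate, C[Si](C)(C)CCOC(=N)C(Cl)(Cl)Cl
Why: Imidate esterification, in which the carboxylic acid protonates the imidate and is O-alkylated at a primary carbon, works for hindered acids, and the less acidic catechol hydroxyls are expected not to react.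

Step 14
Reactants: 21 2-(trimethylsilyl)ethyl carnosate
Product: 22 TMSE 11,12-di-O-methylcarnosate
Conditions: MeI, K2CO3, acetone, reflux, Ar
Reagents that add atoms: iodomethane, CI
Why: Williamson O-methylation of both phenols gives the veratrole-type ring needed for a clean ozonolysis.

Step 15
Reactants: 22 TMSE 11,12-di-O-methylcarnosate
Product: 24 ring-cleaved diester, via hydroperoxy orthoester 23 (not isolated)
Conditions: O3 (1 equiv), CH2Cl2/MeOH, −78 °C; then Me2S
Reagents that add atoms: ozone, [O-][O+]=O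
Why: Ozone should attack the most electron-rich aromatic bond, between the two methoxy-bearing carbons, and cleave it to the muconate-type diester (ozonolysis of a veratrole ring), the resulting diene diester being electron-poor enough to survive one equivalent at −78 °C.

Step 16
Reactants: 24 ring-cleaved diester
Product: 26 enal ester, via diol 25 (not isolated)
Conditions: OsO4 (cat.), NaIO4, 2,6-lutidine, dioxane/H2O, rt
Reagents that add atoms: osmium tetroxide, O=[Os](=O)(=O)=O; sodium periodate, [Na+].[O-]I(=O)(=O)=O (reoxidant that supplies the oxygen)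
Why: Lemieux–Johnson oxidation should select on steric grounds the trisubstituted isopropyl-bearing alkene over the tetrasubstituted ring alkene next to the quaternary C10, leaving the formyl carbon C17 on C8.

Step 17
Reactants: 26 enal ester
Product: 28 11,17-diol, via butenolide 27 (not isolated)
Conditions: LiBH4, THF/MeOH, 0 °C → rt
Reagents that add atoms: none
Why: Borohydride reduction of the aldehyde, lactonisation of the cis hydroxy ester and further reduction of the lactone should give the (Z)-2-butene-1,4-diol, the ester on the quaternary C10 reacting much more slowly with LiBH4.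

Step 18
Reactants: 28 11,17-diol
Product: 29 17-pivalate
Conditions: PivCl (1.05 equiv), pyridine, CH2Cl2, −20 °C
Reagents that add atoms: pivaloyl chloride, CC(C)(C)C(=O)Cl
Why: Sterically controlled acylation by the bulky acid chloride should esterify the C17 hydroxyl, flanked only by the C7 methylene, in preference to the C11 hydroxyl next to the quaternary C10.

Step 19
Reactants: 29 17-pivalate
Product: 30 11-bromide
Conditions: CBr4, PPh3, CH2Cl2, 0 °C
Reagents that add atoms: carbon tetrabromide, BrC(Br)(Br)Br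
Why: The Appel reaction converts the remaining primary allylic alcohol into the bromide under neutral conditions.

Step 20
Reactants: 31 (S)-but-3-yn-2-ol
Product: 32 (S,E)-4-(tributylstannyl)but-3-en-2-ol
Conditions: Bu3SnH, PdCl2(PPh3)2 (2 mol%), THF, 0 °C
Reagents that add atoms: tributyltin hydride, CCCC[SnH](CCCC)CCCC
Why: Palladium-catalysed syn-hydrostannation of the terminal alkyne should give mainly the distal (E)-alkenylstannane, the carbinol stereocentre being untouched.

Step 21
Reactants: 30 11-bromide; 32 (S,E)-4-(tributylstannyl)but-3-en-2-ol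
Product: 33 allylic alcohol
Conditions: Pd2(dba)3 (2.5 mol%), AsPh3, THF, 40 °C
Reagents that add atoms: none
Why: Stille coupling through the π-allylpalladium complex should join the alkenyl group, with retention of its E geometry, to the less hindered primary terminus C11, the allylic pivalate ionising far more slowly than the bromide at this temperature.

### Union and end game

Step 22
Reactants: 33 allylic alcohol; 19 aryl dioxinone
Product: 35 allylic β-keto ester, via acylketene 34 (not isolated)
Conditions: toluene, 110 °C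
Reagents that add atoms: none
Why: Thermal retro-[4+2] of the dioxinone releases the acylketene, which the secondary allylic alcohol traps to give the β-keto ester under neutral conditions (acylketene esterification).

Step 23
Reactants: 35 allylic β-keto ester
Product: 38 α-methylene ketone, via β-keto acid 36 (not isolated), via Mannich base 37 (not isolated)
Conditions: LDA (2.2 equiv), THF, −78 → 50 °C; then CH2=NMe2+ I−, 0 °C → rt; then AcOH, THF, 50 °C
Reagents that add atoms: N,N-dimethylmethyleneiminium iodide (Eschenmoser's salt), C=[N+](C)C.[I-]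
Why: The ester dianion undergoes Carroll rearrangement ([3,3]) through a chair transition state with the carbinol methyl equatorial, which transfers the (S)-carbinol configuration to C12 (R) and gives the E-propenyl group, and aminomethylation of the β-keto acid dianion at C13 followed by decarboxylative elimination (Mannich methylenation) places the methylene regiospecifically between C12 and the C14 ketone.

Step 24
Reactants: 38 α-methylene ketone
Product: 39 (12R,14S) allylic alcohol
Conditions: (R)-2-methyl-CBS-oxazaborolidine (1 equiv), catecholborane, toluene, −78 °C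
Reagents that add atoms: none
Why: Corey–Bakshi–Shibata 1,2-reduction with the (R)-catalyst, the branched alkenyl group acting as the large substituent, should set the (14S) alcohol by reagent control while catecholborane leaves the alkenes alone.

Step 25
Reactants: 39 (12R,14S) allylic alcohol
Product: 40 C14 TBS ether
Conditions: TBSOTf, 2,6-lutidine, CH2Cl2, −78 °C
Reagents that add atoms: tert-butyldimethylsilyl trifluoromethanesulfonate, CC(C)(C)[Si](C)(C)OS(=O)(=O)C(F)(F)F
Why: Silylation of the hindered allylic alcohol with the silyl triflate gives the ether that has to last until the final step.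

Step 26
Reactants: 40 C14 TBS ether
Product: 41 C7′ alcohol
Conditions: PPTS, MeOH/CH2Cl2, 0 °C → rt
Reagents that add atoms: none
Why: Acid-catalysed methanolysis of silyl ethers should remove the triethylsilyl group much faster than the secondary and the aryl tert-butyldimethylsilyl ethers.

Step 27
Reactants: 41 C7′ alcohol
Product: 42 C7′ acetate (diene for ring closure)
Conditions: Ac2O, DMAP, pyridine, CH2Cl2, rt
Reagents that add atoms: acetic anhydride, CC(=O)OC(C)=O
Why: DMAP-catalysed acylation installs the C7′ acetate of the target before the acid-sensitive epoxide exists.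

Step 28
Reactants: 42 C7′ acetate (diene for ring closure)
Product: 43 aryl cycloheptene with Δ8 decalin
Conditions: second-generation Grubbs catalyst (10 mol%), toluene (2 mM), 80 °C, Ar sparge
Reagents that add atoms: none
Why: In this ring-closing metathesis the ruthenium alkylidene formed at the propenyl group can only close on the 1,1-disubstituted aryl alkene to give the trisubstituted cycloheptene, since the decalin alkene is tetrasubstituted and inert and the C13 methylene would give a three-membered ring.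

Step 29
Reactants: 43 aryl cycloheptene with Δ8 decalin
Product: 44 aryl cycloheptene with C8 methylene
Conditions: Pd2(dba)3 (5 mol%), PBu3, HCO2NH4, dioxane, 80 °C
Reagents that add atoms: none
Why: Palladium-catalysed formate hydrogenolysis of the allylic pivalate (Tsuji–Trost ionisation, then hydride transfer from palladium to the more substituted allyl terminus) should give the exocyclic C8=C17 alkene and place hydrogen on the α face of C9, because palladium binds the allyl face away from the axial C10 ester.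

Step 30
Reactants: 44 aryl cycloheptene with C8 methylene
Product: 45 (15′R,16′R)-epoxide
Conditions: dimethyldioxirane (1.1 equiv), acetone/CH2Cl2, −40 °C
Reagents that add atoms: dimethyldioxirane, CC1(C)OO1
Why: Dioxirane epoxidation under neutral conditions should select the electron-rich trisubstituted ring alkene over the two 1,1-disubstituted methylenes and attack the face opposite the C12 side chain and the C14 silyloxy group, giving the epoxide trans to C11.

Step 31
Reactants: 45 (15′R,16′R)-epoxide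
Product: 46 1-aryl cyclohexanecarbaldehyde
Conditions: BF3·OEt2 (1.0 equiv), 2,6-di-tert-butyl-4-methylpyridine, CH2Cl2, −78 °C
Reagents that add atoms: none
Why: BF3 binds the epoxide oxygen and the C15′–O bond ionises, C15′ being tertiary, benzylic and ortho to the silyloxy group, after which the ring bond C16′–C12 on the face opposite the departing oxygen shifts to C15′ while C16′–O becomes the formyl group (Meinwald rearrangement, a semipinacol-type 1,2-shift). The closest known reaction is the Lewis acid-promoted ring contraction of 1-arylcycloalkene oxides to 1-arylcycloalkanecarbaldehydes. The cyclohexane ring C12–C13–C14–Ca–Cb–C15′ is thus closed by a 1,2-alkyl shift that contracts the cycloheptane, not by cyclisation of a chain. The new quaternary stereocentre C15′ is set stereospecifically by the epoxide: C12 migrates with retention and enters C15′ with inversion, so the aryl carbon C14′ ends cis to C11 and the formyl group trans. The step needs carbon rather than hydride migration from C16′, which is favoured because C12 is secondary and allylic to the C13 methylene and because at −78 °C the shift should occur from the first-formed conformer, in which the boron-bound oxygen is still pseudoaxial and the C16′–H bond lies near the plane of the cation. The hindered pyridine base removes adventitious acid, so that the C8 methylene, the C10 ester and the silyl ethers are left alone.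

Step 32
Reactants: 46 1-aryl cyclohexanecarbaldehyde
Product: 48 lactol, via phenol aldehyde 47 (not isolated)
Conditions: Bu4NF (1.1 equiv), AcOH (1.1 equiv), THF, 0 °C
Reagents that add atoms: none
Why: Buffered fluoride should cleave the aryl silyl ether selectively, phenoxide being the better leaving group on silicon, and the freed phenol adds to the neighbouring aldehyde to close the five-membered lactol (hemiacetal formation), the new C16′ centre being of no consequence.

Step 33
Reactants: 48 lactol
Product: 49 protected lactone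
Conditions: Ag2CO3 on Celite, benzene, reflux
Reagents that add atoms: none
Why: Fétizon oxidation converts the lactol into the benzofuranone lactone under neutral conditions that spare the acetate, the silyl ether and the alkenes.

Step 34
Reactants: 49 protected lactone
Product: 50 CNP0558742.1
Conditions: (Me2N)3S+ Me3SiF2− (TASF), DMF, 0 °C → rt; then aq NH4Cl
Reagents that add atoms: none
Why: Fluoride removes the secondary silyl ether and fragments the 2-(trimethylsilyl)ethyl ester to the carboxylate with loss of ethylene (fluoride-induced β-elimination), anhydrous conditions sparing the acetate and the aryl lactone, which would reclose on the mildly acidic work-up if opened.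

## Compound list

1 | (−)-sclareol | C[C@]12CCCC([C@@H]1CC[C@@]([C@@H]2CC[C@](C)(C=C)O)(C)O)(C)C | starting material
2 | labdane-8α,13,14,15-tetraol from 1 (C14 epimers) | OCC(O)[C@](C)(O)CC[C@H]1[C@](C)(O)CC[C@H]2C(C)(C)CCC[C@]12C | intermediate
3 | 8α,13-dihydroxy-15-norlabdan-14-al | O=C[C@](C)(O)CC[C@H]1[C@](C)(O)CC[C@H]2C(C)(C)CCC[C@]12C | intermediate
4 | 8α-hydroxy-14,15-dinorlabdan-13-one | CC(=O)CC[C@H]1[C@](C)(O)CC[C@H]2C(C)(C)CCC[C@]12C | intermediate
5 | 14,15-dinorlabd-8(17)-en-13-one | CC(=O)CC[C@H]1C(=C)CC[C@H]2C(C)(C)CCC[C@]12C | intermediate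
6 | ozonide of 5 (spiro-1,2,4-trioxolane at C8) | CC(=O)CC[C@H]1C2(OCOO2)CC[C@H]2C(C)(C)CCC[C@]12C | intermediate
7 | 14,15,17-trinorlabdane-8,13-dione | CC(=O)CC[C@H]1C(=O)CC[C@H]2C(C)(C)CCC[C@]12C | intermediate
8 | (+)-podocarp-8(14)-en-13-one | O=C1CC[C@H]2C(=C1)CC[C@H]1C(C)(C)CCC[C@]21C | intermediate
9 | podocarpa-8,11,13-trien-13-ol | Oc1ccc2c(c1)CC[C@H]1C(C)(C)CCC[C@]21C | intermediate
10 | 14-bromopodocarpa-8,11,13-trien-13-ol | Oc1ccc2c(c1Br)CC[C@H]1C(C)(C)CCC[C@]21C | intermediate
11 | 14-bromo-13-(TBS-oxy)podocarpa-8,11,13-triene | CC(C)(C)[Si](C)(C)Oc1ccc2c(c1Br)CC[C@H]1C(C)(C)CCC[C@]21C | intermediate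
12 | 14-bromo-13-(TBS-oxy)podocarpa-8,11,13-trien-7-one | CC(C)(C)[Si](C)(C)Oc1ccc2c(c1Br)C(=O)C[C@H]1C(C)(C)CCC[C@]21C | intermediate
13 | (7S)-14-bromo-13-(TBS-oxy)podocarpa-8,11,13-trien-7β-ol | CC(C)(C)[Si](C)(C)Oc1ccc2c(c1Br)[C@@H](O)C[C@H]1C(C)(C)CCC[C@]21C | intermediate
14 | 7β-triethylsilyl ether of 13 | CC(C)(C)[Si](C)(C)Oc1ccc2c(c1Br)[C@@H](O[Si](CC)(CC)CC)C[C@H]1C(C)(C)CCC[C@]21C | intermediate
15 | 2,2,6-trimethyl-4H-1,3-dioxin-4-one | CC1=CC(=O)OC(C)(C)O1 | starting material
16 | lithium dienolate of 15 | C=C1C=C(O[Li])OC(C)(C)O1 | intermediate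
17 | 6-(3-bromobut-3-en-1-yl)-2,2-dimethyl-4H-1,3-dioxin-4-one | C=C(Br)CCC1=CC(=O)OC(C)(C)O1 | intermediate
18 | [13′-(TBS-oxy)-7′β-(TES-oxy)podocarpa-8′,11′,13′-trien-14′-yl]zinc chloride | Cl[Zn]c1c(O[Si](C)(C)C(C)(C)C)ccc2c1[C@@H](O[Si](CC)(CC)CC)C[C@H]1C(C)(C)CCC[C@]21C | intermediate
19 | aryl dioxinone: 6-[3-(aryl)but-3-en-1-yl]-2,2-dimethyl-4H-1,3-dioxin-4-one, aryl as in 18 | C=C(CCC1=CC(=O)OC(C)(C)O1)c1c(O[Si](C)(C)C(C)(C)C)ccc2c1[C@@H](O[Si](CC)(CC)CC)C[C@H]1C(C)(C)CCC[C@]21C | intermediate
20 | carnosic acid | CC(C)C1=C(C(=C2C(=C1)CC[C@@H]3[C@@]2(CCCC3(C)C)C(=O)O)O)O | starting material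
21 | 2-(trimethylsilyl)ethyl carnosate | CC(C)c1cc2CC[C@H]3C(C)(C)CCC[C@]3(C(=O)OCC[Si](C)(C)C)c2c(O)c1O | intermediate
22 | TMSE 11,12-di-O-methylcarnosate | CC(C)c1cc2CC[C@H]3C(C)(C)CCC[C@]3(C(=O)OCC[Si](C)(C)C)c2c(OC)c1OC | intermediate
23 | hydroperoxy orthoester from cleavage of the bond between the two methoxy-bearing carbons of 22 | COC(=O)C1=C(/C=C(/C(C)C)C(OC)(OC)OO)CC[C@H]2C(C)(C)CCC[C@]12C(=O)OCC[Si](C)(C)C | intermediate
24 | ring-cleaved diester: Δ8-decalin TMSE ester (5α-H, 10β-ester) with CO2Me on C9 and a (Z)-2-(methoxycarbonyl)-3-methylbut-1-enyl group on C8 | COC(=O)C1=C(/C=C(/C(C)C)C(=O)OC)CC[C@H]2C(C)(C)CCC[C@]12C(=O)OCC[Si](C)(C)C | intermediate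
25 | vicinal diol of the side-chain alkene of 24 | COC(=O)C1=C(C(O)C(O)(C(C)C)C(=O)OC)CC[C@H]2C(C)(C)CCC[C@]12C(=O)OCC[Si](C)(C)C | intermediate
26 | enal ester: Δ8-decalin TMSE ester with CO2Me on C9 and CHO (C17) on C8 | COC(=O)C1=C(C=O)CC[C@H]2C(C)(C)CCC[C@]12C(=O)OCC[Si](C)(C)C | intermediate
27 | butenolide: lactone between the C11 carbonyl on C9 and C17–O on C8 | O=C1OCC2=C1[C@@]1(C(=O)OCC[Si](C)(C)C)CCCC(C)(C)[C@@H]1CC2 | intermediate
28 | 11,17-diol: Δ8-decalin TMSE ester with CH2OH on C9 (C11) and on C8 (C17) | OCC1=C(CO)CC[C@H]2C(C)(C)CCC[C@]12C(=O)OCC[Si](C)(C)C | intermediate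
29 | 17-pivalate of 28 | OCC1=C(COC(=O)C(C)(C)C)CC[C@H]2C(C)(C)CCC[C@]12C(=O)OCC[Si](C)(C)C | intermediate
30 | 11-bromide of 29 | BrCC1=C(COC(=O)C(C)(C)C)CC[C@H]2C(C)(C)CCC[C@]12C(=O)OCC[Si](C)(C)C | intermediate
31 | (S)-but-3-yn-2-ol | C[C@H](O)C#C | starting material
32 | (S,E)-4-(tributylstannyl)but-3-en-2-ol | C[C@H](O)/C=C/[Sn](CCCC)(CCCC)CCCC | intermediate
33 | allylic alcohol: (S,E)-4-hydroxypent-2-enyl group on C9 of the Δ8-decalin 17-pivalate TMSE ester | C[C@H](O)/C=C/CC1=C(COC(=O)C(C)(C)C)CC[C@H]2C(C)(C)CCC[C@]12C(=O)OCC[Si](C)(C)C | intermediate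
34 | acylketene from 19 | O=C=CC(=O)CCC(=C)c1c(O[Si](C)(C)C(C)(C)C)ccc2c1[C@@H](O[Si](CC)(CC)CC)C[C@H]1C(C)(C)CCC[C@]21C | intermediate
35 | allylic β-keto ester: ester of 33 with the 3-oxo-6-arylhept-6-enoic acid from 34 | C[C@H](OC(=O)CC(=O)CCC(=C)c1c(O[Si](C)(C)C(C)(C)C)ccc2c1[C@@H](O[Si](CC)(CC)CC)C[C@H]1C(C)(C)CCC[C@]21C)/C=C/CC1=C(COC(=O)C(C)(C)C)CC[C@H]2C(C)(C)CCC[C@]12C(=O)OCC[Si](C)(C)C | intermediate
36 | β-keto acid after the [3,3] shift (12R, C13 epimers; formed as its dilithium salt) | C/C=C/[C@@H](CC1=C(COC(=O)C(C)(C)C)CC[C@H]2C(C)(C)CCC[C@]12C(=O)OCC[Si](C)(C)C)C(C(=O)O)C(=O)CCC(=C)c1c(O[Si](C)(C)C(C)(C)C)ccc2c1[C@@H](O[Si](CC)(CC)CC)C[C@H]1C(C)(C)CCC[C@]21C | intermediate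
37 | Mannich base: C13 dimethylaminomethyl derivative of 36 | C/C=C/[C@@H](CC1=C(COC(=O)C(C)(C)C)CC[C@H]2C(C)(C)CCC[C@]12C(=O)OCC[Si](C)(C)C)C(CN(C)C)(C(=O)O)C(=O)CCC(=C)c1c(O[Si](C)(C)C(C)(C)C)ccc2c1[C@@H](O[Si](CC)(CC)CC)C[C@H]1C(C)(C)CCC[C@]21C | intermediate
38 | α-methylene ketone (12R): C13=CH2, C14 ketone, E-propenyl on C12 | C/C=C/[C@@H](CC1=C(COC(=O)C(C)(C)C)CC[C@H]2C(C)(C)CCC[C@]12C(=O)OCC[Si](C)(C)C)C(=C)C(=O)CCC(=C)c1c(O[Si](C)(C)C(C)(C)C)ccc2c1[C@@H](O[Si](CC)(CC)CC)C[C@H]1C(C)(C)CCC[C@]21C | intermediate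
39 | (12R,14S) allylic alcohol | C/C=C/[C@@H](CC1=C(COC(=O)C(C)(C)C)CC[C@H]2C(C)(C)CCC[C@]12C(=O)OCC[Si](C)(C)C)C(=C)[C@@H](O)CCC(=C)c1c(O[Si](C)(C)C(C)(C)C)ccc2c1[C@@H](O[Si](CC)(CC)CC)C[C@H]1C(C)(C)CCC[C@]21C | intermediate
40 | C14 TBS ether of 39 | C/C=C/[C@@H](CC1=C(COC(=O)C(C)(C)C)CC[C@H]2C(C)(C)CCC[C@]12C(=O)OCC[Si](C)(C)C)C(=C)[C@@H](O[Si](C)(C)C(C)(C)C)CCC(=C)c1c(O[Si](C)(C)C(C)(C)C)ccc2c1[C@@H](O[Si](CC)(CC)CC)C[C@H]1C(C)(C)CCC[C@]21C | intermediate
41 | C7′ alcohol (7′β-OH) | C/C=C/[C@@H](CC1=C(COC(=O)C(C)(C)C)CC[C@H]2C(C)(C)CCC[C@]12C(=O)OCC[Si](C)(C)C)C(=C)[C@@H](O[Si](C)(C)C(C)(C)C)CCC(=C)c1c(O[Si](C)(C)C(C)(C)C)ccc2c1[C@@H](O)C[C@H]1C(C)(C)CCC[C@]21C | intermediate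
42 | C7′ acetate (diene for ring closure) | C/C=C/[C@@H](CC1=C(COC(=O)C(C)(C)C)CC[C@H]2C(C)(C)CCC[C@]12C(=O)OCC[Si](C)(C)C)C(=C)[C@@H](O[Si](C)(C)C(C)(C)C)CCC(=C)c1c(O[Si](C)(C)C(C)(C)C)ccc2c1[C@@H](OC(C)=O)C[C@H]1C(C)(C)CCC[C@]21C | intermediate
43 | aryl cycloheptene (C15′=C16′) with Δ8-decalin 17-pivalate | C(C1=C(COC(=O)C(C)(C)C)CC[C@H]2C(C)(C)CCC[C@]12C(=O)OCC[Si](C)(C)C)[C@H]1C(=C)[C@@H](O[Si](C)(C)C(C)(C)C)CCC(c2c(O[Si](C)(C)C(C)(C)C)ccc3c2[C@@H](OC(C)=O)C[C@H]2C(C)(C)CCC[C@]32C)=C1 | intermediate
44 | aryl cycloheptene with C8 methylene (9α-H) | C=C1CC[C@H]2C(C)(C)CCC[C@]2(C(=O)OCC[Si](C)(C)C)[C@H]1C[C@H]1C(=C)[C@@H](O[Si](C)(C)C(C)(C)C)CCC(c2c(O[Si](C)(C)C(C)(C)C)ccc3c2[C@@H](OC(C)=O)C[C@H]2C(C)(C)CCC[C@]32C)=C1 | intermediate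
45 | (15′R,16′R)-epoxide, oxygen trans to C11 | C=C1CC[C@H]2C(C)(C)CCC[C@]2(C(=O)OCC[Si](C)(C)C)[C@H]1C[C@H]2C(=C)[C@@H](O[Si](C)(C)C(C)(C)C)CC[C@]3(c4c(O[Si](C)(C)C(C)(C)C)ccc5c4[C@@H](OC(C)=O)C[C@H]4C(C)(C)CCC[C@]54C)O[C@H]23 | intermediate
46 | 1-aryl cyclohexanecarbaldehyde (C16′ formyl on C15′, aryl cis to C11) | C=C1CC[C@H]2C(C)(C)CCC[C@]2(C(=O)OCC[Si](C)(C)C)[C@H]1C[C@H]1C(=C)[C@@H](O[Si](C)(C)C(C)(C)C)CC[C@@]1(C=O)c1c(O[Si](C)(C)C(C)(C)C)ccc2c1[C@@H](OC(C)=O)C[C@H]1C(C)(C)CCC[C@]21C | intermediate
47 | phenol aldehyde (aryl silyl ether of 46 removed) | C=C1CC[C@H]2C(C)(C)CCC[C@]2(C(=O)OCC[Si](C)(C)C)[C@H]1C[C@H]1C(=C)[C@@H](O[Si](C)(C)C(C)(C)C)CC[C@@]1(C=O)c1c(O)ccc2c1[C@@H](OC(C)=O)C[C@H]1C(C)(C)CCC[C@]21C | intermediate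
48 | lactol (C16′ epimers) | C=C1CC[C@H]2C(C)(C)CCC[C@]2(C(=O)OCC[Si](C)(C)C)[C@H]1C[C@H]1C(=C)[C@@H](O[Si](C)(C)C(C)(C)C)CC[C@]12C(O)Oc1ccc3c(c12)[C@@H](OC(C)=O)C[C@H]1C(C)(C)CCC[C@]31C | intermediate
49 | lactone with C14 TBS ether and TMSE ester | C=C1CC[C@H]2C(C)(C)CCC[C@]2(C(=O)OCC[Si](C)(C)C)[C@H]1C[C@H]1C(=C)[C@@H](O[Si](C)(C)C(C)(C)C)CC[C@]12C(=O)Oc1ccc3c(c12)[C@@H](OC(C)=O)C[C@H]1C(C)(C)CCC[C@]31C | intermediate
50 | CNP0558742.1 | C=C1CC[C@H]2C(C)(C)CCC[C@]2(C(=O)O)[C@H]1C[C@H]1C(=C)[C@@H](O)CC[C@]12C(=O)Oc1ccc3c(c12)[C@@H](OC(C)=O)C[C@H]1C(C)(C)CCC[C@]31C | target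

## Step count and risks

Total step count: 34.
Longest linear sequence: 24 steps (steps 1–10, 12 and 22–34, from (−)-sclareol).

Steps most likely to fail:

1. Step 31 (ring contraction). If the benzylic cation lives long enough for the ring to relax, hydride instead of C12 may shift from C16′ and give the 2-aryl cycloheptanone, or the C14 silyloxy oxygen may capture the cation across the ring. The fallback sets out from 44 and comes back at 46; it replaces the cationic shift by the anionic semipinacol shift of a halohydrin, in which the migrating ring bond is held antiperiplanar to the leaving bromide. Alkene 44 is treated with N-bromosuccinimide in aqueous THF at 0 °C; the bromonium ion forms on the face away from C11 and water opens it at the benzylic carbon to give bromohydrin F1. KHMDS (1 equiv, THF, −78 → 0 °C) closes F1 to the epimeric epoxide F2, whose oxygen is cis to C11. MgBr2·OEt2 in toluene opens F2 at C15′ with inversion to the tertiary bromide F3 (as its magnesium alkoxide). On warming, the alkoxide expels bromide while the ring bond C16′–C12 shifts, and the two inversions at C15′ lead to the same aldehyde 46.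

2. Step 28 (ring-closing metathesis). Ring closure at the crowded aryl alkene, which is flanked by the ortho silyl ether and the peri C7′ acetate, may be slower than cross-metathesis of the propenyl groups or decay of the catalyst. The fallback sets out from 42 and comes back at 43; it closes the ring on a less crowded substrate. Buffered Bu4NF (AcOH, THF, 0 °C) removes only the aryl silyl ether to give the phenol diene F4; ring-closing metathesis with the same ruthenium catalyst gives the phenol cycloheptene F5; TBSOTf and 2,6-lutidine then restore the aryl silyl ether to give 43.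

3. Step 29 (release of the C8 methylene). Hydride may be transferred to the primary allyl terminus (giving the Δ8 alkene with a C17 methyl group) or to the β face of C9. The fallback sets out from 43 and comes back at 44; it replaces hydride transfer from palladium by the sigmatropic loss of nitrogen from an allylic diazene, which can only deliver hydrogen to C9. Palladium-catalysed allylic substitution of the pivalate (Pd2(dba)3, PPh3, Et3N, THF) with N-isopropylidene-N′-2-nitrobenzenesulfonyl hydrazine at the primary terminus C17 gives the sulfonyl hydrazone F6. Hydrolysis in trifluoroethanol/water/AcOH releases the allylic diazene F7, which loses nitrogen by a retro-ene shift, placing hydrogen on C9 and forming the C8=C17 alkene of 44.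

## Further compounds

F1 | step 31 | bromohydrin from 44: C16′–Br trans to C11, C15′–OH cis to C11 | C=C1CC[C@H]2C(C)(C)CCC[C@]2(C(=O)OCC[Si](C)(C)C)[C@H]1C[C@H]1C(=C)[C@@H](O[Si](C)(C)C(C)(C)C)CC[C@](O)(c2c(O[Si](C)(C)C(C)(C)C)ccc3c2[C@@H](OC(C)=O)C[C@H]2C(C)(C)CCC[C@]32C)[C@@H]1Br
F2 | step 31 | epimeric epoxide, oxygen cis to C11 | C=C1CC[C@H]2C(C)(C)CCC[C@]2(C(=O)OCC[Si](C)(C)C)[C@H]1C[C@H]2C(=C)[C@@H](O[Si](C)(C)C(C)(C)C)CC[C@@]3(c4c(O[Si](C)(C)C(C)(C)C)ccc5c4[C@@H](OC(C)=O)C[C@H]4C(C)(C)CCC[C@]54C)O[C@@H]23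
F3 | step 31 | tertiary bromide: C15′–Br trans to C11, C16′–OH cis to C11 (formed as magnesium alkoxide) | C=C1CC[C@H]2C(C)(C)CCC[C@]2(C(=O)OCC[Si](C)(C)C)[C@H]1C[C@H]1C(=C)[C@@H](O[Si](C)(C)C(C)(C)C)CC[C@@](Br)(c2c(O[Si](C)(C)C(C)(C)C)ccc3c2[C@@H](OC(C)=O)C[C@H]2C(C)(C)CCC[C@]32C)[C@H]1O
F4 | step 28 | phenol diene (42 without the aryl silyl group) | C/C=C/[C@@H](CC1=C(COC(=O)C(C)(C)C)CC[C@H]2C(C)(C)CCC[C@]12C(=O)OCC[Si](C)(C)C)C(=C)[C@@H](O[Si](C)(C)C(C)(C)C)CCC(=C)c1c(O)ccc2c1[C@@H](OC(C)=O)C[C@H]1C(C)(C)CCC[C@]21C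
F5 | step 28 | phenol cycloheptene (43 without the aryl silyl group) | C(C1=C(COC(=O)C(C)(C)C)CC[C@H]2C(C)(C)CCC[C@]12C(=O)OCC[Si](C)(C)C)[C@H]1C(=C)[C@@H](O[Si](C)(C)C(C)(C)C)CCC(c2c(O)ccc3c2[C@@H](OC(C)=O)C[C@H]2C(C)(C)CCC[C@]32C)=C1
F6 | step 29 | sulfonyl hydrazone: C17 N-allylated N-isopropylidene-2-nitrobenzenesulfonyl hydrazide of 43 | C(C1=C(CN(N=C(C)C)S(=O)(=O)c4ccccc4[N+](=O)[O-])CC[C@H]2C(C)(C)CCC[C@]12C(=O)OCC[Si](C)(C)C)[C@H]1C(=C)[C@@H](O[Si](C)(C)C(C)(C)C)CCC(c2c(O[Si](C)(C)C(C)(C)C)ccc3c2[C@@H](OC(C)=O)C[C@H]2C(C)(C)CCC[C@]32C)=C1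
F7 | step 29 | allylic diazene at C17 | C(C1=C(CN=N)CC[C@H]2C(C)(C)CCC[C@]12C(=O)OCC[Si](C)(C)C)[C@H]1C(=C)[C@@H](O[Si](C)(C)C(C)(C)C)CCC(c2c(O[Si](C)(C)C(C)(C)C)ccc3c2[C@@H](OC(C)=O)C[C@H]2C(C)(C)CCC[C@]32C)=C1
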